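**Plan**

- Carbons are numbered C1 (lactone carbonyl) to C20 along the chain; the ring oxygen sits on C5 and the hydroxyls on C7, C9 and C11.
- Retrosynthetic cuts: O1–C1 and C2–C3 (lactonisation, acetate Claisen), then C9–C10 (aldol, with C11–H from ketone reduction); C3 and C9 are then rejoined, and C5–C6/C8–C9 are cut as a [4+3] cycloaddition of furan with an oxyallyl cation.
- Enabling feature: C3, C5, C7 and C9 carry oxygen on alternate carbons with C5–O/C7–O syn. C3–C9 is therefore the seven-carbon perimeter of an 8-oxabicyclo[3.2.1]octan-6-one (bridge oxygen on C5 and C9, ketone at C3), which a Baeyer–Villiger oxidation cuts between C3 and C9.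
- Forward order: oxabicycle by [4+3] → ketone → six-membered lactone acetal by ring expansion → open C3–C9 chain → C10–C20 joined at C9 → C1–C2 joined at C3 → dihydropyranone ring closed last.
- Stereochemistry: C5/C7 syn comes from the rigid meso bicycle (equatorial C7–O), and the absolute sense from hydroboration with (Ipc)2BH, which differentiates the two enantiotopic alkene carbons. C9 is set by 1,3-anti induction from C7–OBn in the aldol, and C11 by 1,3-syn reduction directed by C9–OH.

Key step: step 6

Assumption: the sense of induction of (Ipc)2BH on the meso alkene 6 is taken to parallel that on norbornene, which calls for the (+)-reagent made from (−)-α-pinene; should it prove opposite, the antipodal reagent is used and nothing else changes.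

**Route**

Step 1
Reactants: 1 furan; 2 1,1,3,3-tetrabromopropan-2-one
Product: 4 8-oxabicyclo[3.2.1]oct-6-en-3-one, via dibromo ketone 3 (not isolated)
Conditions: Zn–Ag couple, THF, −10 °C → rt; then Zn–Cu couple, NH4Cl, MeOH, −78 °C → rt
Reagents that add atoms: none
Why: Reductive generation of the dibromo-oxyallyl cation from 2 and its [4+3] cycloaddition to furan, followed by zinc debromination of the α,α'-dibromo ketone, is the standard entry to this meso bicycle.

Step 2
Reactants: 4 8-oxabicyclo[3.2.1]oct-6-en-3-one
Product: 5 meso 8-oxabicyclo[3.2.1]oct-6-en-3-ol with equatorial hydroxyl (OH on the side of the oxygen bridge)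
Conditions: SmI2, i-PrOH, THF, rt
Reagents that add atoms: none
Why: Ketyl reduction by samarium diiodide with an alcohol proton source runs under thermodynamic control and should give mainly the equatorial alcohol, the configuration that later becomes the C5/C7 syn relationship, while the isolated alkene is inert to the reagent.

Step 3
Reactants: 5 equatorial alcohol
Product: 6 meso 3-(benzyloxy)-8-oxabicyclo[3.2.1]oct-6-ene (benzyloxy equatorial)
Conditions: NaH, BnBr, n-Bu4NI (cat.), THF/DMF, 0 °C → rt
Reagents that add atoms: benzyl bromide, BrCc1ccccc1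
Why: Williamson etherification of the unhindered secondary alkoxide installs a group that survives peracid, Lewis acid and enolate steps and later directs the aldol from C7.

Step 4
Reactants: 6 meso benzyl ether
Product: 8 (1S,3S,5S,6R)-3-(benzyloxy)-8-oxabicyclo[3.2.1]octan-6-ol, via alkyldiisopinocampheylborane 7 (not isolated)
Conditions: (+)-(Ipc)2BH (crystalline, from (−)-α-pinene), THF, −25 → 0 °C; then NaOH, H2O2 (aq.), 0 °C → rt
Reagents that add atoms: hydrogen peroxide, OO
Why: Brown asymmetric hydroboration–oxidation, in which the chiral dialkylborane adds syn from the exo face and distinguishes the two enantiotopic alkene carbons of meso 6, so that oxygen ends up on the carbon that becomes C3; this one event fixes the absolute configuration at C5 and C7, and the new carbinol centre is removed in step 5.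

Step 5
Reactants: 8 exo-alcohol
Product: 9 (1R,3S,5S)-3-(benzyloxy)-8-oxabicyclo[3.2.1]octan-6-one
Conditions: (n-Pr)4N[RuO4] (cat.), N-methylmorpholine N-oxide, 4 Å molecular sieves, CH2Cl2, rt
Reagents that add atoms: none
Why: Ley–Griffith oxidation of the secondary alcohol under neutral conditions gives the strained ketone without base-induced opening of the β-alkoxy ketone.

Step 6
Reactants: 9 (1R,3S,5S)-3-(benzyloxy)-8-oxabicyclo[3.2.1]octan-6-one
Product: 10 (1R,5R,7S)-7-(benzyloxy)-2,9-dioxabicyclo[3.3.1]nonan-3-one
Conditions: m-CPBA, NaHCO3, CH2Cl2, 0 °C → rt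
Reagents that add atoms: m-CPBA (3-chloroperoxybenzoic acid), O=C(OO)c1cccc(Cl)c1
Why: The peracid adds to the ketone carbon C3 to give the Criegee peroxy hemiketal, and the C3–C9 bond antiperiplanar to the O–O bond shifts from carbon to oxygen with loss of 3-chlorobenzoate (Baeyer–Villiger oxidation; closest precedent is the peracid oxidation of α-alkoxy bridged ketones such as 7-oxanorbornanones and 8-oxabicyclo[3.2.1]octan-6-ones to lactone acetals). The new six-membered 1,3-dioxan-4-one ring (C9, inserted O, C3, C4, C5, bridge O) arises not by cyclisation but by ring expansion of the five-membered oxolanone through this 1,2-shift, the tetrahydropyran ring being carried over unchanged. No stereocentre is created: C9 migrates with retention and C5 and C7 are untouched, so the syn C5–O/C7–O relationship is preserved while C3 becomes the acyl carbon and C9 a masked aldehyde. The step needs regioselective migration of the bridgehead C9 rather than the C4 methylene, and this is secured by the lone pairs of the bridge oxygen on C9, which stabilise the electron-deficient migrating carbon, together with its higher substitution. Chemoselectivity is not at issue, since the alkene is gone and the benzyl ether is inert to buffered peracid.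

Step 7
Reactants: 10 lactone acetal
Product: 11 methyl 2-[(2R,4S)-4-(benzyloxy)-6-methoxyoxan-2-yl]acetate (anomeric mixture)
Conditions: MeOH, H2SO4 (cat.), rt
Reagents that add atoms: methanol, CO
Why: Acid-catalysed methanolysis (transesterification of the acyloxy-acetal lactone, then Fischer acetalisation of the released lactol) gives the monocyclic methyl ester methyl acetal; both anomers converge in step 8 and C5/C7 are not involved.

Step 8
Reactants: 11 methyl ester methyl acetal
Product: 12 methyl (3R,5S)-5-(benzyloxy)-6-(1,3-dithian-2-yl)-3-hydroxyhexanoate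
Conditions: HS(CH2)3SH, BF3·OEt2, CH2Cl2, −20 → 0 °C
Reagents that add atoms: propane-1,3-dithiol, SCCCS
Why: Lewis-acid transthioacetalisation, in which ionisation of the 2-deoxy glycosidic acetal and capture by the dithiol opens the ring to the thermodynamically favoured 1,3-dithiane and frees the C5 hydroxyl, the benzyl ether and ester tolerating the short cold exposure.

Step 9
Reactants: 12 hydroxy dithiane
Product: 13 methyl (3R,5S)-5-(benzyloxy)-3-[(tert-butyldimethylsilyl)oxy]-6-(1,3-dithian-2-yl)hexanoate
Conditions: TBSCl, imidazole, DMF, rt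
Reagents that add atoms: tert-butyldimethylsilyl chloride, CC(C)(C)[Si](C)(C)Cl
Why: Standard silylation of the secondary alcohol blocks the C5 oxygen so that the aldehyde released next cannot reclose to the lactol.

Step 10
Reactants: 13 silyl ether dithiane
Product: 14 methyl (3R,5S)-5-(benzyloxy)-3-[(tert-butyldimethylsilyl)oxy]-7-oxoheptanoate
Conditions: MeI, CaCO3, MeCN/H2O (9:1), 45 °C
Reagents that add atoms: water, O
Why: Alkylative hydrolysis of the dithiane (S-methylation, then attack of water) under carbonate buffering unmasks the C9 aldehyde without acid or strong base, so the silyl ether survives and β-elimination of the C7 benzyloxy group is avoided.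

Step 11
Reactants: 15 undecan-2-one
Product: 17 trimethyl(undec-1-en-2-yloxy)silane, via lithium enolate 16 (not isolated)
Conditions: LiN(i-Pr)2, THF, −78 °C; then Me3SiCl, −78 °C → rt
Reagents that add atoms: chlorotrimethylsilane, C[Si](C)(C)Cl
Why: Kinetic deprotonation of the methyl ketone at the methyl group and O-silylation of the enolate give the terminal enol silane needed for the Mukaiyama aldol.

Step 12
Reactants: 14 aldehyde; 17 enol silane
Product: 18 methyl (3R,5R,7R)-5-(benzyloxy)-3-[(tert-butyldimethylsilyl)oxy]-7-hydroxy-9-oxooctadecanoate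
Conditions: BF3·OEt2, CH2Cl2, −78 °C; aqueous work-up
Reagents that add atoms: none
Why: Mukaiyama aldol addition under non-chelating BF3 activation forms C9–C10, and the β-benzyloxy aldehyde should react through the dipole-minimised conformer (polar 1,3-induction), placing the new C9 carbinol 1,3-anti to C7–OBn.

Step 13
Reactants: 18 β-hydroxy ketone
Product: 20 methyl (3R,5R,7S,9S)-5-(benzyloxy)-3-[(tert-butyldimethylsilyl)oxy]-7,9-dihydroxyoctadecanoate, via diethylboron chelate 19 (not isolated)
Conditions: Et2BOMe, THF/MeOH (4:1), −78 °C; then NaBH4, −78 °C; MeOH co-evaporation on work-up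
Reagents that add atoms: none
Why: Narasaka–Prasad reduction, in which the C9 hydroxyl and the C11 ketone are held in a six-membered boron chelate and external hydride attacks axially, sets C11 1,3-syn to C9 while the methyl ester is untouched at −78 °C.

Step 14
Reactants: 20 syn-diol ester
Product: 21 tert-butyl (5R,7R,9S,11S)-7-(benzyloxy)-5-[(tert-butyldimethylsilyl)oxy]-9,11-dihydroxy-3-oxoicosanoate
Conditions: LiCH2CO2t-Bu (6 equiv, from t-BuOAc and LiN(i-Pr)2), THF, −78 → −30 °C; aq. NH4Cl
Reagents that add atoms: tert-butyl acetate (used as its lithium enolate), CC(=O)OC(C)(C)C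
Why: Crossed Claisen condensation forms C2–C3: excess ester enolate first converts the two hydroxyls to alkoxides and then acylates at the methyl ester faster than it deprotonates it, the β-keto ester being stored as its enolate until the quench.

Step 15
Reactants: 21 silyloxy β-keto ester
Product: 23 (6R)-6-[(2R,4S,6S)-2-(benzyloxy)-4,6-dihydroxypentadecyl]-4-hydroxy-5,6-dihydro-2H-pyran-2-one, via desilylated hydroxy keto ester 22 (not isolated)
Conditions: aq. HF, MeCN, 0 °C → rt; extractive work-up, then TFA, CH2Cl2, 0 °C → rt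
Reagents that add atoms: none
Why: Fluoride-mediated desilylation frees the C5 hydroxyl and TFA then brings about acid-catalysed lactonisation onto C1 with loss of the tert-butyl group as isobutene, closing the 4-hydroxy-5,6-dihydropyran-2-one (enol form of the β-keto lactone), while C7 stays benzylated so that it cannot ketalise the C3 carbonyl.

Step 16
Reactants: 23 benzyl-protected lactone
Product: 24 (6R)-4-hydroxy-6-[(2R,4S,6S)-2,4,6-trihydroxypentadecyl]-5,6-dihydro-2H-pyran-2-one (target)
Conditions: H2 (1 atm), Pd/C, EtOAc, rt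
Reagents that add atoms: none
Why: Hydrogenolysis of the benzyl ether over palladium on carbon releases the C7 hydroxyl; the enolised β-keto lactone is reduced only under forcing conditions and no stereocentre is touched.

**Compound list**

1 | furan | c1ccoc1 | starting material
2 | 1,1,3,3-tetrabromopropan-2-one | O=C(C(Br)Br)C(Br)Br | starting material
3 | 2,4-dibromo-8-oxabicyclo[3.2.1]oct-6-en-3-one (mixture of bromine epimers, not isolated) | O=C1C(Br)[C@@H]2C=C[C@@H](O2)C1Br | intermediate
4 | 8-oxabicyclo[3.2.1]oct-6-en-3-one (meso) | O=C1C[C@@H]2C=C[C@H](C1)O2 | intermediate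
5 | meso 8-oxabicyclo[3.2.1]oct-6-en-3-ol, hydroxyl equatorial (cis to the oxygen bridge) | O[C@H]1C[C@@H]2C=C[C@H](C1)O2 | intermediate
6 | meso 3-(benzyloxy)-8-oxabicyclo[3.2.1]oct-6-ene, benzyloxy equatorial | c1ccccc1CO[C@H]1C[C@@H]2C=C[C@H](C1)O2 | intermediate
7 | B-[3-(benzyloxy)-8-oxabicyclo[3.2.1]oct-6-exo-yl]diisopinocampheylborane (boron in place of the hydroxyl of 8, not isolated) | B([C@H]1C[C@H]2C[C@@H]([C@@H]1C)C2(C)C)([C@H]1C[C@H]2C[C@@H]([C@@H]1C)C2(C)C)[C@@H]1C[C@H]2C[C@H](OCc3ccccc3)C[C@@H]1O2 | intermediate
8 | (1S,3S,5S,6R)-3-(benzyloxy)-8-oxabicyclo[3.2.1]octan-6-ol (6-exo-hydroxyl) | O[C@@H]1C[C@H]2C[C@H](OCc3ccccc3)C[C@@H]1O2 | intermediate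
9 | (1R,3S,5S)-3-(benzyloxy)-8-oxabicyclo[3.2.1]octan-6-one | O=C1C[C@H]2C[C@H](OCc3ccccc3)C[C@@H]1O2 | intermediate
10 | (1R,5R,7S)-7-(benzyloxy)-2,9-dioxabicyclo[3.3.1]nonan-3-one | O=C1C[C@H]2C[C@H](OCc3ccccc3)C[C@@H](O1)O2 | intermediate
11 | methyl 2-[(2R,4S)-4-(benzyloxy)-6-methoxyoxan-2-yl]acetate (anomeric mixture) | COC(=O)C[C@H]1C[C@H](OCc2ccccc2)CC(OC)O1 | intermediate
12 | methyl (3R,5S)-5-(benzyloxy)-6-(1,3-dithian-2-yl)-3-hydroxyhexanoate | COC(=O)C[C@H](O)C[C@H](OCc1ccccc1)CC1SCCCS1 | intermediate
13 | methyl (3R,5S)-5-(benzyloxy)-3-[(tert-butyldimethylsilyl)oxy]-6-(1,3-dithian-2-yl)hexanoate | COC(=O)C[C@H](O[Si](C)(C)C(C)(C)C)C[C@H](OCc1ccccc1)CC1SCCCS1 | intermediate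
14 | methyl (3R,5S)-5-(benzyloxy)-3-[(tert-butyldimethylsilyl)oxy]-7-oxoheptanoate | COC(=O)C[C@H](O[Si](C)(C)C(C)(C)C)C[C@H](OCc1ccccc1)CC=O | intermediate
15 | undecan-2-one | CCCCCCCCCC(C)=O | starting material
16 | lithium undec-1-en-2-olate (not isolated) | [Li+].[O-]C(=C)CCCCCCCCC | intermediate
17 | trimethyl(undec-1-en-2-yloxy)silane | C=C(CCCCCCCCC)O[Si](C)(C)C | intermediate
18 | methyl (3R,5R,7R)-5-(benzyloxy)-3-[(tert-butyldimethylsilyl)oxy]-7-hydroxy-9-oxooctadecanoate | COC(=O)C[C@H](O[Si](C)(C)C(C)(C)C)C[C@H](OCc1ccccc1)C[C@@H](O)CC(=O)CCCCCCCCC | intermediate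
19 | 7-O-diethylboryl derivative of 18, chelated to the C9 ketone of the octadecanoate (not isolated) | COC(=O)C[C@H](O[Si](C)(C)C(C)(C)C)C[C@H](OCc1ccccc1)C[C@@H](OB(CC)CC)CC(=O)CCCCCCCCC | intermediate
20 | methyl (3R,5R,7S,9S)-5-(benzyloxy)-3-[(tert-butyldimethylsilyl)oxy]-7,9-dihydroxyoctadecanoate | COC(=O)C[C@H](O[Si](C)(C)C(C)(C)C)C[C@H](OCc1ccccc1)C[C@@H](O)C[C@@H](O)CCCCCCCCC | intermediate
21 | tert-butyl (5R,7R,9S,11S)-7-(benzyloxy)-5-[(tert-butyldimethylsilyl)oxy]-9,11-dihydroxy-3-oxoicosanoate | CC(C)(C)OC(=O)CC(=O)C[C@H](O[Si](C)(C)C(C)(C)C)C[C@H](OCc1ccccc1)C[C@@H](O)C[C@@H](O)CCCCCCCCC | intermediate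
22 | tert-butyl (5R,7R,9S,11S)-7-(benzyloxy)-5,9,11-trihydroxy-3-oxoicosanoate (not isolated) | CC(C)(C)OC(=O)CC(=O)C[C@H](O)C[C@H](OCc1ccccc1)C[C@@H](O)C[C@@H](O)CCCCCCCCC | intermediate
23 | (6R)-6-[(2R,4S,6S)-2-(benzyloxy)-4,6-dihydroxypentadecyl]-4-hydroxy-5,6-dihydro-2H-pyran-2-one | CCCCCCCCC[C@H](O)C[C@H](O)C[C@@H](OCc2ccccc2)C[C@@H]1CC(O)=CC(=O)O1 | intermediate
24 | (6R)-4-hydroxy-6-[(2R,4S,6S)-2,4,6-trihydroxypentadecyl]-5,6-dihydro-2H-pyran-2-one | CCCCCCCCC[C@H](O)C[C@H](O)C[C@@H](O)C[C@@H]1CC(O)=CC(=O)O1 | target

**Count and risks**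

Total step count: 16. Longest linear sequence: 15 steps (steps 1–10 and 12–16); step 11 is a one-step side branch.

Steps most likely to fail:

1. Step 4. The risk is insufficient discrimination of the two enantiotopic alkene carbons, or induction in the opposite sense, which would erode or invert the absolute configuration of the whole series. The fallback sets out from 6 and returns at 8. Alkene 6 is hydroborated with BH3·THF and oxidised (NaOH, H2O2) to the racemic exo-alcohol F1. F1 is then resolved by enzyme-catalysed transesterification (immobilised Candida antarctica lipase B, vinyl acetate, t-BuOMe, rt). Kazlauskas' rule predicts acylation of the (6R)-carbinol, giving the acetate of 8 F2, which is separated from the unreacted enantiomer and methanolysed (K2CO3, MeOH) to 8. Should the enzyme prefer the other enantiomer, the unreacted alcohol is 8 itself.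

2. Step 12. The risk is weak 1,3-anti facial selectivity at C9 in the BF3-mediated addition, leaving a C9 epimer that is hard to remove. The fallback sets out from 14 and returns at 20; it reverses the polarity of the aldol so that the benzyloxy group controls C11 by 1,5-anti induction. MeMgBr is added to 14 (THF, −78 °C, the ester being spared) to give the secondary alcohol methyl (3R,5R)-5-(benzyloxy)-3-[(tert-butyldimethylsilyl)oxy]-7-hydroxyoctanoate F3 as a mixture of carbinol epimers. Oxidation with Dess–Martin periodinane gives the methyl ketone F4. Enolisation with (c-Hex)2BCl and Et3N (Et2O, −78 °C) gives the dicyclohexylboron enolate F5. F5 adds to decanal and, after H2O2 work-up, gives the 1,5-anti aldol F6, in which the C11 carbinol is anti to C7–OBn. Narasaka–Prasad reduction of F6 (Et2BOMe, NaBH4, −78 °C), now directed by the C11 hydroxyl, sets C9 syn to C11 and delivers 20.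

3. Step 14. The risk is proton transfer from C4 to the ester enolate followed by β-elimination of the C5 silyloxy group, or stalling of the acylation in the polyalkoxide aggregate. The fallback sets out from 20 and returns at 21. The methyl ester of 20 is reduced with (i-Bu)2AlH (excess to cover the two hydroxyls, CH2Cl2, −78 °C) to the aldehyde F7. F7 is homologated by the Roskamp reaction (tert-butyl diazoacetate, SnCl2 cat., CH2Cl2, rt), in which addition of the diazo ester and 1,2-hydride shift with loss of N2 give the β-keto ester 21 under essentially neutral conditions.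

**Further compounds**

F1 | step 4 | racemic 6-exo-alcohol (racemate of 8; the enantiomer of 8 is drawn) | O[C@H]1C[C@@H]2C[C@@H](OCc3ccccc3)C[C@H]1O2
F2 | step 4 | 6-O-acetyl derivative of 8 | CC(=O)O[C@@H]1C[C@H]2C[C@H](OCc3ccccc3)C[C@@H]1O2
F3 | step 12 | methyl (3R,5R)-5-(benzyloxy)-3-[(tert-butyldimethylsilyl)oxy]-7-hydroxyoctanoate (C7 epimers) | COC(=O)C[C@H](O[Si](C)(C)C(C)(C)C)C[C@H](OCc1ccccc1)CC(C)O
F4 | step 12 | methyl (3R,5S)-5-(benzyloxy)-3-[(tert-butyldimethylsilyl)oxy]-7-oxooctanoate | COC(=O)C[C@H](O[Si](C)(C)C(C)(C)C)C[C@H](OCc1ccccc1)CC(C)=O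
F5 | step 12 | dicyclohexylboron enolate of F4 (terminal enolate) | COC(=O)C[C@H](O[Si](C)(C)C(C)(C)C)C[C@H](OCc1ccccc1)CC(=C)OB(C1CCCCC1)C1CCCCC1
F6 | step 12 | methyl (3R,5S,9S)-5-(benzyloxy)-3-[(tert-butyldimethylsilyl)oxy]-9-hydroxy-7-oxooctadecanoate | COC(=O)C[C@H](O[Si](C)(C)C(C)(C)C)C[C@H](OCc1ccccc1)CC(=O)C[C@@H](O)CCCCCCCCC
F7 | step 14 | (3R,5R,7S,9S)-5-(benzyloxy)-3-[(tert-butyldimethylsilyl)oxy]-7,9-dihydroxyoctadecanal | O=CC[C@H](O[Si](C)(C)C(C)(C)C)C[C@H](OCc1ccccc1)C[C@@H](O)C[C@@H](O)CCCCCCCCC
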